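## Retrosynthetic overview
- The C3–CH2Ar bond is made last. The target comes from the silyl ketene acetal of (R)-β-(3,4,5-trimethoxybenzyl)butyrolactone and the guaiacyl p-quinone methide obtained by dehydrogenating creosol. This new 1,6-benzylation sets C3 anti to C4 and needs no phenol protection.
- The lactone ring comes from a catalytic enantioselective Baeyer–Villiger ring expansion (C-to-O 1,2-shift) of prochiral 3-(3,4,5-trimethoxybenzyl)cyclobutanone. This is the key step and sets C4.
- The cyclobutanone comes from a Negishi coupling of (3-oxocyclobutyl)methylzinc bromide with 5-chloro-1,2,3-trimethoxybenzene.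
- Both arenes come from ortho-bromination and copper-catalysed methoxylation: ring A from 4-chlorophenol, ring B from p-cresol.
- Ring order: both benzene rings and the four-membered carbocycle are bought. The only ring made is the γ-lactone, by four-to-five expansion in step 4.

Assumption: 3-(bromomethyl)cyclobutan-1-one is taken as a catalogue building block, and the ligand antipode used in step 4 is the one a test run shows to give the (R)-lactone (both antipodes are accessible).

## Route

Step 1
Reactants: 1 para-chlorophenol (4-chlorophenol)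
Product: 2 dibromide 2,6-dibromo-4-chlorophenol
Conditions: Br2 (2.05 equiv), AcOH, 20 °C
Reagents that add atoms: bromine, BrBr
Why: Electrophilic aromatic bromination, in which the OH group directs to both free ortho positions because chlorine blocks the para position; no stereocentre is formed.

Step 2
Reactants: 2 dibromide 2,6-dibromo-4-chlorophenol
Product: 4 aryl chloride 5-chloro-1,2,3-trimethoxybenzene, via sodium 4-chloro-2,6-dimethoxyphenolate 3 (not isolated)
Conditions: NaOMe (5 equiv), CuBr (10 mol %), DMF/MeOH, 110 °C; cool to 25 °C, MeI (4 equiv)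
Reagents that add atoms: sodium methoxide, [Na+].[O-]C; iodomethane, CI
Why: Ullmann-type copper-catalysed methoxylation replaces both C–Br bonds while the stronger C–Cl bond on the electron-rich phenolate stays untouched, and the phenolate left in the pot is then O-methylated (Williamson ether synthesis).

Step 3
Reactants: 4 aryl chloride 5-chloro-1,2,3-trimethoxybenzene; 5 bromide 3-(bromomethyl)cyclobutan-1-one
Product: 7 cyclobutanone 3-(3,4,5-trimethoxybenzyl)cyclobutan-1-one, via (3-oxocyclobutyl)methylzinc bromide 6 (not isolated)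
Conditions: 5, Zn dust (1.5 equiv, activated by BrCH2CH2Br/Me3SiCl), LiCl, THF, 40 °C; then 4, Pd(OAc)2 (2 mol %), SPhos (4 mol %), THF, 50 °C
Reagents that add atoms: none
Why: Negishi coupling, in which LiCl-assisted zinc insertion gives a ketone-tolerant primary alkylzinc and SPhos-ligated zerovalent palladium inserts into the aryl chloride and eliminates reductively faster than β-hydride loss; the product is achiral.

Step 4
Reactants: 7 cyclobutanone 3-(3,4,5-trimethoxybenzyl)cyclobutan-1-one
Product: 8 lactone (4R)-4-(3,4,5-trimethoxybenzyl)dihydrofuran-2(3H)-one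
Conditions: Sc(OTf)3 (5 mol %), chiral N,N'-dioxide ligand (pipecolic-acid-derived bis-amide, 2,6-diisopropylanilide arms, 5 mol %), mCPBA (1.2 equiv), EtOAc, −20 °C
Reagents that add atoms: meta-chloroperoxybenzoic acid, O=C(OO)c1cccc(Cl)c1
Why: Desymmetrising asymmetric Baeyer–Villiger ring expansion (key step), in which the peracid adds to the strained ketone held on the chiral scandium complex and only the enantiotopic CH2 lying antiperiplanar to the O–O bond in the favoured Criegee adduct shifts from C to O, making the lactone and fixing C4 as R.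

Step 5
Reactants: 9 p-cresol (4-methylphenol)
Product: 10 bromocresol 2-bromo-4-methylphenol
Conditions: Br2 (1.0 equiv), CH2Cl2, 0 °C
Reagents that add atoms: bromine, BrBr
Why: Electrophilic aromatic bromination ortho to OH (para is blocked by CH3) stops at the monobromide with one equivalent of bromine in the cold.

Step 6
Reactants: 10 bromocresol 2-bromo-4-methylphenol
Product: 11 creosol (2-methoxy-4-methylphenol)
Conditions: NaOMe (3 equiv), CuBr (10 mol %), DMF/MeOH, 110 °C; 1 M HCl work-up
Reagents that add atoms: sodium methoxide, [Na+].[O-]C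
Why: Ullmann-type copper-catalysed methoxylation of an ortho-bromophenolate, the same robust reaction type as in step 2.

Step 7
Reactants: 8 lactone (4R)-4-(3,4,5-trimethoxybenzyl)dihydrofuran-2(3H)-one; 11 creosol (2-methoxy-4-methylphenol)
Product: 16 (3R,4R)-3-(4-hydroxy-3-methoxybenzyl)-4-(3,4,5-trimethoxybenzyl)dihydrofuran-2(3H)-one (target), via lithium enolate 12 (not isolated), via silyl ketene acetal 13 (not isolated), via quinone methide 14 (not isolated), via aryl silyl ether 15 (not isolated)
Conditions: (a) 8, LiN(SiMe3)2 (1.1 equiv), THF, −78 °C; Me3SiCl (1.1 equiv), −78 to 0 °C; evaporate, take up crude 13 in CH2Cl2, −78 °C; (b) 11 (1.5 equiv), Ag2O (3 equiv), 4 Å MS, CH2Cl2 (0.02 M), 0 °C, dark, 15 min, filter through Celite/MgSO4 under Ar straight into (a); −78 to −20 °C; (c) 1 M HCl, THF, 0 °C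
Reagents that add atoms: none
Why: Proposed new method: dehydrogenative 1,6-benzylation of a lactone silyl ketene acetal by an unstabilised guaiacyl p-quinone methide made by C–H oxidation; Ag2O removes the phenolic and one benzylic hydrogen of 11 (phenoxyl radical, then second oxidation and deprotonation) to give 14, which persists only in cold dilute solution because its self-addition is second order; its exocyclic CH2 is unhindered and attack there restores aromaticity, so the strongly π-nucleophilic cyclic ketene acetal 13 should add without a catalyst; the silyl group then moves from the oxocarbenium oxygen to the phenoxide to give neutral 15, so no phenoxide remains to attack a second 14; the electrophile approaches the flat dihydrofuran on the face opposite the C4 benzyl group, which sets C3 as R (3,4-trans, also the thermodynamic isomer); the closest known reaction types are the 1,6-conjugate (vinylogous Mukaiyama–Michael) addition of silyl ketene acetals and enolates to stabilised 2,6-di-tert-butyl-7-aryl p-quinone methides, the Ag2O dehydrogenation of 4-alkylphenols, and the anti-selective enolate benzylation of β-benzylbutyrolactones.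

## Compound list
1 | 4-chlorophenol | Oc1ccc(Cl)cc1 | starting material
2 | 2,6-dibromo-4-chlorophenol | Oc1c(Br)cc(Cl)cc1Br | intermediate
3 | sodium 4-chloro-2,6-dimethoxyphenolate (not isolated) | [Na+].[O-]c1c(OC)cc(Cl)cc1OC | intermediate
4 | 5-chloro-1,2,3-trimethoxybenzene | COc1cc(Cl)cc(OC)c1OC | intermediate
5 | 3-(bromomethyl)cyclobutan-1-one | O=C1CC(CBr)C1 | starting material
6 | (3-oxocyclobutyl)methylzinc bromide (not isolated) | O=C1CC(C[Zn]Br)C1 | intermediate
7 | 3-(3,4,5-trimethoxybenzyl)cyclobutan-1-one (achiral) | O=C1CC(Cc2cc(OC)c(OC)c(OC)c2)C1 | intermediate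
8 | (4R)-4-(3,4,5-trimethoxybenzyl)dihydrofuran-2(3H)-one | O=C1C[C@@H](Cc2cc(OC)c(OC)c(OC)c2)CO1 | intermediate
9 | p-cresol (4-methylphenol) | Cc1ccc(O)cc1 | starting material
10 | 2-bromo-4-methylphenol | Cc1ccc(O)c(Br)c1 | intermediate
11 | creosol (2-methoxy-4-methylphenol) | Cc1ccc(O)c(OC)c1 | intermediate
12 | lithium enolate of 8, lithium (4R)-4-(3,4,5-trimethoxybenzyl)-4,5-dihydrofuran-2-olate (not isolated) | [Li]OC1=C[C@@H](Cc2cc(OC)c(OC)c(OC)c2)CO1 | intermediate
13 | (4R)-2-(trimethylsilyloxy)-4-(3,4,5-trimethoxybenzyl)-4,5-dihydrofuran (not isolated) | C[Si](C)(C)OC1=C[C@@H](Cc2cc(OC)c(OC)c(OC)c2)CO1 | intermediate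
14 | 2-methoxy-4-methylidenecyclohexa-2,5-dien-1-one (not isolated) | C=C1C=CC(=O)C(OC)=C1 | intermediate
15 | (3R,4R)-3-[3-methoxy-4-(trimethylsilyloxy)benzyl]-4-(3,4,5-trimethoxybenzyl)dihydrofuran-2(3H)-one (not isolated) | COc1cc(C[C@H]2C(=O)OC[C@@H]2Cc2cc(OC)c(OC)c(OC)c2)ccc1O[Si](C)(C)C | intermediate
16 | (3R,4R)-3-(4-hydroxy-3-methoxybenzyl)-4-(3,4,5-trimethoxybenzyl)dihydrofuran-2(3H)-one | COc1cc(C[C@H]2C(=O)OC[C@@H]2Cc2cc(OC)c(OC)c(OC)c2)ccc1O | target

## Step count and risks
Total step count: 7. Longest linear sequence: 5 (steps 1, 2, 3, 4, 7).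

**Steps most likely to fail**

**Step 7 (the new step).**
- Risks:
  - Ag2O may give ortho C–C phenol dimers of 11 instead of 14.
  - 14 may oligomerise before it meets 13.
  - Traces of water or unreacted 11 may destroy 13. This only returns 8, which can be recovered.
- Fallback (known chemistry), from 11 back to 16:
  - Treat 11 with Boc2O and DMAP (cat.) in CH2Cl2 to give tert-butyl (2-methoxy-4-methylphenyl) carbonate F1.
  - Wohl–Ziegler bromination (NBS, AIBN, PhCF3, 80 °C) gives 4-(bromomethyl)-2-methoxyphenyl tert-butyl carbonate F2.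
  - The lithium enolate 12 (from 8 with LiN(SiMe3)2, THF, −78 °C) is alkylated by F2 anti to the C4 benzyl group. This gives (3R,4R)-3-[4-(tert-butoxycarbonyloxy)-3-methoxybenzyl]-4-(3,4,5-trimethoxybenzyl)dihydrofuran-2(3H)-one F3.
  - CF3CO2H in CH2Cl2 at 20 °C removes the carbonate and gives 16.
  - This costs three extra steps.

**Step 3.**
- Risks:
  - The (3-oxocyclobutyl)methyl radical formed during zinc insertion can open to an α-keto radical.
  - The electron-rich aryl chloride may add slowly to palladium.
- Fallback, from 4 back to 7, builds the four-membered ring on the arene side chain instead of coupling a preformed ring: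
  - Suzuki allylation of 4 (allylboronic acid pinacol ester, Pd(OAc)2, SPhos, K3PO4, THF/H2O, 60 °C) gives 5-allyl-1,2,3-trimethoxybenzene F4.
  - Dichloroketene cycloaddition (Cl3CCOCl, Zn/Cu couple, Et2O) gives racemic 2,2-dichloro-3-(3,4,5-trimethoxybenzyl)cyclobutan-1-one F5.
  - Zn in AcOH removes both chlorines and gives 7.

**Step 4.**
- Risk: the flexible benzyl substituent may give only moderate ee.
- Fallback, from 7 back to 8, replaces catalytic desymmetrisation with a racemic ring expansion and a classical resolution:
  - mCPBA and NaHCO3 in CH2Cl2 at 0 °C give racemic 4-(3,4,5-trimethoxybenzyl)dihydrofuran-2(3H)-one F6.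
  - Aminolysis with (R)-1-phenylethylamine and AlMe3 gives two hydroxy amides, separated by crystallisation or chromatography. They are (3R)-4-hydroxy-N-[(1R)-1-phenylethyl]-3-(3,4,5-trimethoxybenzyl)butanamide F7 and its (3S) diastereomer (3S)-4-hydroxy-N-[(1R)-1-phenylethyl]-3-(3,4,5-trimethoxybenzyl)butanamide F8.
  - Heating F7 in 2 M H2SO4/dioxane closes the lactone and gives enantiopure 8.
  - At most half of the material is used.

## Further compounds
F1 | step 7 | tert-butyl (2-methoxy-4-methylphenyl) carbonate | Cc1ccc(OC(=O)OC(C)(C)C)c(OC)c1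
F2 | step 7 | 4-(bromomethyl)-2-methoxyphenyl tert-butyl carbonate | BrCc1ccc(OC(=O)OC(C)(C)C)c(OC)c1
F3 | step 7 | (3R,4R)-3-[4-(tert-butoxycarbonyloxy)-3-methoxybenzyl]-4-(3,4,5-trimethoxybenzyl)dihydrofuran-2(3H)-one | COc1cc(C[C@H]2C(=O)OC[C@@H]2Cc2cc(OC)c(OC)c(OC)c2)ccc1OC(=O)OC(C)(C)C
F4 | step 3 | 5-allyl-1,2,3-trimethoxybenzene | C=CCc1cc(OC)c(OC)c(OC)c1
F5 | step 3 | racemic 2,2-dichloro-3-(3,4,5-trimethoxybenzyl)cyclobutan-1-one | O=C1CC(Cc2cc(OC)c(OC)c(OC)c2)C1(Cl)Cl
F6 | step 4 | racemic 4-(3,4,5-trimethoxybenzyl)dihydrofuran-2(3H)-one | O=C1CC(Cc2cc(OC)c(OC)c(OC)c2)CO1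
F7 | step 4 | (3R)-4-hydroxy-N-[(1R)-1-phenylethyl]-3-(3,4,5-trimethoxybenzyl)butanamide | OC[C@@H](CC(=O)N[C@H](C)c1ccccc1)Cc1cc(OC)c(OC)c(OC)c1
F8 | step 4 | (3S)-4-hydroxy-N-[(1R)-1-phenylethyl]-3-(3,4,5-trimethoxybenzyl)butanamide | OC[C@H](CC(=O)N[C@H](C)c1ccccc1)Cc1cc(OC)c(OC)c(OC)c1
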